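The 14-membered ring is opened at C12–C13: the C13 allylic carbinol next to the E-trisubstituted C11=C12 alkene is the signature of a reductive alkyne–aldehyde coupling. One nickel-catalysed operation closes the carbocycle in the endocyclic mode, forms the C12–C13 bond, sets the E-alkene and delivers C13 as a silyl ether. Its precursor is a seco-ynal: a trans-4,5-disubstituted γ-lactone (C1, C14, C15, C16) carrying the C13 aldehyde on C14 and, on C1, a chain with the C3–C4 epoxide, the C7=C8 alkene and a methyl-capped C11≡C12 alkyne. The chain comes from geraniol, the lactone from (S)-5-(hydroxymethyl)butenolide, joined by a Giese addition; C13 is finally acetylated with inversion.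

Key step: step 13

Remarks on the chemistry (locants are cembrane locants: lactone C1, C14, C15, C16; epoxide C3–C4; alkenes C7=C8 and C11=C12; C17 is the methylene carbon).
- Epoxide: a radical beside an epoxide opens it, and a syn-diol made from the E-alkene of geraniol would close to the cis-epoxide. The C3–C4 unit is therefore carried through the radical step as a free diol whose C3 has been inverted by a Payne rearrangement. Mesylate closure inverts C3 back and the tertiary C4 is never touched. No acetonide is needed, because a β-hydroxyalkyl radical does not fragment.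
- Assumption: the nickel step is taken to follow 1,2-induction from C14 (polar Felkin–Anh), which places the C13 oxygen anti to the C14 oxygen (13R). The acetate is therefore introduced with inversion. Any 13S material is acetylated with retention (Ac2O, pyridine) and reaches the same target.
- CIP descriptors at C3 change with the neighbouring substituent (Se, I or C); the SMILES strings carry the configurations.

Step 1
Reactants: 1 geraniol
Product: 2 tert-butyl{[(2E)-3,7-dimethylocta-2,6-dien-1-yl]oxy}dimethylsilane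
Conditions: TBSCl, imidazole, CH2Cl2, 0 °C to rt
Reagents that add atoms: tert-butyldimethylsilyl chloride, CC(C)(C)[Si](C)(C)Cl
Why: Imidazole-promoted silyl ether formation masks the primary allylic alcohol against the organolithium chemistry of step 4.

Step 2
Reactants: 2 tert-butyl{[(2E)-3,7-dimethylocta-2,6-dien-1-yl]oxy}dimethylsilane
Product: 3 (2E,6E)-8-[(tert-butyldimethylsilyl)oxy]-2,6-dimethylocta-2,6-dien-1-ol
Conditions: SeO2 (cat.), t-BuOOH, salicylic acid (cat.), CH2Cl2, 0 °C to rt
Reagents that add atoms: tert-butyl hydroperoxide, CC(C)(C)OO (oxygen relayed through catalytic SeO2, O=[Se]=O)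
Why: Riley allylic oxidation (ene reaction, then [2,3]-sigmatropic shift) attacks the electron-richer distal alkene and hydroxylates the methyl group trans to the chain, which fixes the E geometry of the later C7=C8 alkene, while the alkene next to the silyl ether is deactivated.

Step 3
Reactants: 3 (2E,6E)-8-[(tert-butyldimethylsilyl)oxy]-2,6-dimethylocta-2,6-dien-1-ol
Product: 4 {[(2E,6E)-8-bromo-3,7-dimethylocta-2,6-dien-1-yl]oxy}(tert-butyl)dimethylsilane
Conditions: CBr4, PPh3, CH2Cl2, −20 to 0 °C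
Reagents that add atoms: carbon tetrabromide, BrC(Br)(Br)Br
Why: Appel bromination converts the primary allylic alcohol into the bromide under neutral conditions that leave the silyl ether and both alkene geometries untouched.

Step 4
Reactants: 4 {[(2E,6E)-8-bromo-3,7-dimethylocta-2,6-dien-1-yl]oxy}(tert-butyl)dimethylsilane; 5 propyne
Product: 8 tert-butyl{[(2E,6E)-3,7-dimethyldodeca-2,6-dien-10-yn-1-yl]oxy}dimethylsilane, via 1,3-dilithiopropyne 6 (not isolated), via lithium acetylide 7 (not isolated)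
Conditions: propyne, n-BuLi (2 equiv per propyne), TMEDA, Et2O–hexane, −78 to 0 °C; 4, −78 °C to rt; then MeI, THF–DMPU, 0 °C to rt
Reagents that add atoms: iodomethane, CI
Why: Propargylation with the propyne dianion: the sp3 carbanion of 6 displaces the primary allylic bromide by SN2 (forming C9–C10), and the acetylide that remains is capped in the same flask by methyl iodide, giving the methyl alkyne without allene formation.

Step 5
Reactants: 8 tert-butyl{[(2E,6E)-3,7-dimethyldodeca-2,6-dien-10-yn-1-yl]oxy}dimethylsilane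
Product: 9 (2E,6E)-3,7-dimethyldodeca-2,6-dien-10-yn-1-ol
Conditions: Bu4NF, THF, 0 °C to rt
Reagents that add atoms: none
Why: Fluoride-mediated desilylation frees the allylic alcohol that must direct the epoxidation.

Step 6
Reactants: 9 (2E,6E)-3,7-dimethyldodeca-2,6-dien-10-yn-1-ol
Product: 10 [(2S,3S)-3-methyl-3-[(3E)-4-methylnon-3-en-7-yn-1-yl]oxiran-2-yl]methanol
Conditions: Ti(OiPr)4 (cat.), L-(+)-diethyl tartrate (cat.), t-BuOOH, 4 Å molecular sieves, CH2Cl2, −20 °C
Reagents that add atoms: tert-butyl hydroperoxide, CC(C)(C)OO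
Why: Sharpless asymmetric epoxidation: the titanium tartrate complex binds the allylic alcohol and delivers oxygen only to the C3=C4 alkene, and L-(+)-tartrate sets both epoxide centres (3S,4S in cembrane locants), the configuration of the target.

Step 7
Reactants: 10 [(2S,3S)-3-methyl-3-[(3E)-4-methylnon-3-en-7-yn-1-yl]oxiran-2-yl]methanol
Product: 12 (2S,3S,6E)-3,7-dimethyl-1-(phenylselanyl)dodec-6-en-10-yne-2,3-diol, via terminal epoxy alcohol 11 (not isolated)
Conditions: PhSeH (slow addition), NaOH (0.5 M aq.), t-BuOH, 70 °C, argon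
Reagents that add atoms: benzeneselenol, [SeH]c1ccccc1
Why: Payne rearrangement with nucleophilic trapping: in aqueous base the C2 alkoxide opens the epoxide at C3 with inversion to the terminal C2–C3 epoxide 11, which the selenolate opens at primary C2 much faster than it attacks the hindered trisubstituted epoxide, so that C3 is inverted, the tertiary C4 is untouched and a radical precursor sits on C2.

Step 8
Reactants: 13 (S)-5-(hydroxymethyl)furan-2(5H)-one
Product: 14 (S)-5-{[(tert-butyldiphenylsilyl)oxy]methyl}furan-2(5H)-one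
Conditions: TBDPSCl, imidazole, CH2Cl2, 0 °C to rt
Reagents that add atoms: tert-butyldiphenylsilyl chloride, CC(C)(C)[Si](Cl)(c1ccccc1)c1ccccc1
Why: Silyl ether formation at the primary alcohol gives a bulky group that shields one face of the butenolide and survives every step up to step 11.

Step 9
Reactants: 12 (2S,3S,6E)-3,7-dimethyl-1-(phenylselanyl)dodec-6-en-10-yne-2,3-diol; 14 (S)-5-{[(tert-butyldiphenylsilyl)oxy]methyl}furan-2(5H)-one
Product: 15 (4S,5S)-5-{[(tert-butyldiphenylsilyl)oxy]methyl}-4-[(2R,3S,6E)-2,3-dihydroxy-3,7-dimethyldodec-6-en-10-yn-1-yl]oxolan-2-one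
Conditions: 14 (3 equiv, about 1 M), (Me3Si)3SiH (syringe pump), Et3B (cat.), air, toluene, 25 °C
Reagents that add atoms: none
Why: Giese addition: the silyl radical abstracts the phenylselanyl group, the primary β-hydroxyalkyl radical at C2 adds to the butenolide β-carbon anti to the silyloxymethyl group, which sets C1 trans to C14, and the α-lactone radical is reduced by the silane, the excess of acceptor keeping addition ahead of 6-exo closure onto C7=C8 and of 1,5-hydrogen transfer.

Step 10
Reactants: 15 (4S,5S)-5-{[(tert-butyldiphenylsilyl)oxy]methyl}-4-[(2R,3S,6E)-2,3-dihydroxy-3,7-dimethyldodec-6-en-10-yn-1-yl]oxolan-2-one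
Product: 17 (4S,5S)-5-{[(tert-butyldiphenylsilyl)oxy]methyl}-4-{[(2S,3S)-3-methyl-3-[(3E)-4-methylnon-3-en-7-yn-1-yl]oxiran-2-yl]methyl}oxolan-2-one, via secondary mesylate 16 (not isolated)
Conditions: MsCl, Et3N, CH2Cl2, −10 °C; then DBU, 25 °C
Reagents that add atoms: none
Why: Selective sulfonylation of the secondary over the tertiary hydroxyl is followed by an intramolecular Williamson closure (3-exo-tet) in which the C4 oxygen displaces the mesylate with inversion at C3, which restores the trans (3S,4S) epoxide, and the non-nucleophilic base spares the lactone.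

Step 11
Reactants: 17 (4S,5S)-5-{[(tert-butyldiphenylsilyl)oxy]methyl}-4-{[(2S,3S)-3-methyl-3-[(3E)-4-methylnon-3-en-7-yn-1-yl]oxiran-2-yl]methyl}oxolan-2-one
Product: 18 (4S,5S)-5-(hydroxymethyl)-4-{[(2S,3S)-3-methyl-3-[(3E)-4-methylnon-3-en-7-yn-1-yl]oxiran-2-yl]methyl}oxolan-2-one
Conditions: Bu4NF, AcOH, THF, 0 °C to rt
Reagents that add atoms: none
Why: Fluoride desilylation buffered with acetic acid frees the primary alcohol without opening the lactone or the epoxide.

Step 12
Reactants: 18 (4S,5S)-5-(hydroxymethyl)-4-{[(2S,3S)-3-methyl-3-[(3E)-4-methylnon-3-en-7-yn-1-yl]oxiran-2-yl]methyl}oxolan-2-one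
Product: 19 (2S,3S)-3-{[(2S,3S)-3-methyl-3-[(3E)-4-methylnon-3-en-7-yn-1-yl]oxiran-2-yl]methyl}-5-oxooxolane-2-carbaldehyde (seco-ynal)
Conditions: Dess–Martin periodinane, NaHCO3, CH2Cl2, 0 °C to rt; used at once
Reagents that add atoms: none
Why: Dess–Martin oxidation under buffered conditions gives the α-oxygenated aldehyde without epimerising C14 or opening the epoxide.

Step 13
Reactants: 19 (2S,3S)-3-{[(2S,3S)-3-methyl-3-[(3E)-4-methylnon-3-en-7-yn-1-yl]oxiran-2-yl]methyl}-5-oxooxolane-2-carbaldehyde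
Product: 20 (1S,3S,4S,7E,11E,13R,14S)-3,4-epoxy-13-[(triethylsilyl)oxy]-17-norcembra-7,11-dien-16,14-olide
Conditions: Ni(cod)2 (25 mol %), IMes (1,3-dimesitylimidazol-2-ylidene, 25 mol %), Et3SiH (5 equiv), THF, 45 °C, 19 added by syringe pump, final 0.003 M
Reagents that add atoms: triethylsilane, CC[SiH](CC)CC
Why: Zerovalent nickel carrying IMes binds the C11≡C12 alkyne and the C13 aldehyde and undergoes oxidative cyclisation to an oxanickelacyclopentene in which C12 is bonded to C13; σ-bond metathesis of the Ni–O bond with Et3SiH gives the silyl ether and a nickel hydride, and C–H reductive elimination places hydrogen on C11 cis to the new bond, which is the E alkene. The closest known reaction type is the nickel/carbene-catalysed reductive macrocyclisation of ynals with silanes. The 14-membered ring closes in the endocyclic mode, both alkyne carbons entering the ring: the compact carbene IMes lets the larger, tether-bearing C11 sit on nickel and the bond form at the methyl-bearing C12, whereas very bulky carbenes would push towards the exocyclic 13-membered ring. The new C13 centre is controlled by 1,2-induction from C14: C12 should add anti to the C14–O bond of the lactone (polar Felkin–Anh), which gives the 13R ether, although the tether may erode this preference. The step needs bond formation at C12 and ring closure in preference to oligomerisation, secured by the methyl cap, the ligand and slow addition at high dilution; the saturated lactone, the trisubstituted epoxide and the C7=C8 alkene offer nickel no competing site. The C13 configuration is not critical, because a 13S epimer reaches 25 by plain acetylation.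

Step 14
Reactants: 20 (1S,3S,4S,7E,11E,13R,14S)-3,4-epoxy-13-[(triethylsilyl)oxy]-17-norcembra-7,11-dien-16,14-olide
Product: 23 (1S,3S,4S,7E,11E,13R,14S)-3,4-epoxy-13-[(triethylsilyl)oxy]cembra-7,11,15(17)-trien-16,14-olide, via Mannich base 21 (not isolated), via ammonium iodide 22 (not isolated)
Conditions: LiN(iPr)2, THF, −78 °C; CH2=NMe2+ I−, −78 °C to rt; then MeI, rt; then NaHCO3 (aq.), CH2Cl2, rt
Reagents that add atoms: N,N-dimethylmethyleneiminium iodide, C=[N+](C)C.[I-]
Why: Eschenmoser α-methylenation: the lithium enolate at C15, the only enolisable position, is aminomethylated, and quaternisation followed by mild base elimination of trimethylamine gives the exocyclic alkene while the silyl ether protects C13.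

Step 15
Reactants: 23 (1S,3S,4S,7E,11E,13R,14S)-3,4-epoxy-13-[(triethylsilyl)oxy]cembra-7,11,15(17)-trien-16,14-olide
Product: 24 (1S,3S,4S,7E,11E,13R,14S)-3,4-epoxy-13-hydroxycembra-7,11,15(17)-trien-16,14-olide
Conditions: Bu4NF, AcOH, THF, 0 °C
Reagents that add atoms: none
Why: Buffered fluoride cleavage of the triethylsilyl ether avoids conjugate addition to the methylene lactone and opening of the epoxide.

Step 16
Reactants: 24 (1S,3S,4S,7E,11E,13R,14S)-3,4-epoxy-13-hydroxycembra-7,11,15(17)-trien-16,14-olide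
Product: 25 (1S,3S,4S,7E,11E,13S,14S)-13-acetoxy-3,4-epoxycembra-7,11,15(17)-trien-16,14-olide
Conditions: PPh3, AcOH, toluene, 0 °C; DIAD added last, 0 °C to rt
Reagents that add atoms: acetic acid, CC(=O)O
Why: Mitsunobu esterification: the C13 oxyphosphonium ion is displaced by acetate in an SN2 reaction with inversion (13R to 13S), and the adjacent C14–O bond disfavours ionisation and allylic transposition.

Compound list
1 | geraniol, (2E)-3,7-dimethylocta-2,6-dien-1-ol | CC(C)=CCC/C(C)=C/CO | starting material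
2 | tert-butyl{[(2E)-3,7-dimethylocta-2,6-dien-1-yl]oxy}dimethylsilane | CC(C)=CCC/C(C)=C/CO[Si](C)(C)C(C)(C)C | intermediate
3 | (2E,6E)-8-[(tert-butyldimethylsilyl)oxy]-2,6-dimethylocta-2,6-dien-1-ol | OC/C(C)=C/CC/C(C)=C/CO[Si](C)(C)C(C)(C)C | intermediate
4 | {[(2E,6E)-8-bromo-3,7-dimethylocta-2,6-dien-1-yl]oxy}(tert-butyl)dimethylsilane | BrC/C(C)=C/CC/C(C)=C/CO[Si](C)(C)C(C)(C)C | intermediate
5 | propyne | CC#C | starting material
6 | 1,3-dilithiopropyne | [Li]CC#C[Li] | intermediate
7 | lithium (5E,9E)-11-[(tert-butyldimethylsilyl)oxy]-5,9-dimethylundeca-5,9-dien-1-yn-1-ide (lithium acetylide) | [Li]C#CCC/C(C)=C/CC/C(C)=C/CO[Si](C)(C)C(C)(C)C | intermediate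
8 | tert-butyl{[(2E,6E)-3,7-dimethyldodeca-2,6-dien-10-yn-1-yl]oxy}dimethylsilane | CC#CCC/C(C)=C/CC/C(C)=C/CO[Si](C)(C)C(C)(C)C | intermediate
9 | (2E,6E)-3,7-dimethyldodeca-2,6-dien-10-yn-1-ol | CC#CCC/C(C)=C/CC/C(C)=C/CO | intermediate
10 | [(2S,3S)-3-methyl-3-[(3E)-4-methylnon-3-en-7-yn-1-yl]oxiran-2-yl]methanol | OC[C@@H]1O[C@@]1(C)CC/C=C(\C)CCC#CC | intermediate
11 | (2S,5E)-6-methyl-2-[(2R)-oxiran-2-yl]undec-5-en-9-yn-2-ol (terminal epoxy alcohol) | C1O[C@H]1[C@@](C)(O)CC/C=C(\C)CCC#CC | intermediate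
12 | (2S,3S,6E)-3,7-dimethyl-1-(phenylselanyl)dodec-6-en-10-yne-2,3-diol | c1ccccc1[Se]C[C@@H](O)[C@@](C)(O)CC/C=C(\C)CCC#CC | intermediate
13 | (S)-5-(hydroxymethyl)furan-2(5H)-one | O=C1C=C[C@@H](CO)O1 | starting material
14 | (S)-5-{[(tert-butyldiphenylsilyl)oxy]methyl}furan-2(5H)-one | O=C1C=C[C@@H](CO[Si](c2ccccc2)(c2ccccc2)C(C)(C)C)O1 | intermediate
15 | (4S,5S)-5-{[(tert-butyldiphenylsilyl)oxy]methyl}-4-[(2R,3S,6E)-2,3-dihydroxy-3,7-dimethyldodec-6-en-10-yn-1-yl]oxolan-2-one | O=C1C[C@H](C[C@@H](O)[C@@](C)(O)CC/C=C(\C)CCC#CC)[C@@H](CO[Si](c2ccccc2)(c2ccccc2)C(C)(C)C)O1 | intermediate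
16 | (2R,3S,6E)-1-[(2S,3S)-2-{[(tert-butyldiphenylsilyl)oxy]methyl}-5-oxooxolan-3-yl]-3-hydroxy-3,7-dimethyldodec-6-en-10-yn-2-yl methanesulfonate (secondary mesylate) | O=C1C[C@H](C[C@@H](OS(C)(=O)=O)[C@@](C)(O)CC/C=C(\C)CCC#CC)[C@@H](CO[Si](c2ccccc2)(c2ccccc2)C(C)(C)C)O1 | intermediate
17 | (4S,5S)-5-{[(tert-butyldiphenylsilyl)oxy]methyl}-4-{[(2S,3S)-3-methyl-3-[(3E)-4-methylnon-3-en-7-yn-1-yl]oxiran-2-yl]methyl}oxolan-2-one | O=C1C[C@H](C[C@@H]2O[C@@]2(C)CC/C=C(\C)CCC#CC)[C@@H](CO[Si](c3ccccc3)(c3ccccc3)C(C)(C)C)O1 | intermediate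
18 | (4S,5S)-5-(hydroxymethyl)-4-{[(2S,3S)-3-methyl-3-[(3E)-4-methylnon-3-en-7-yn-1-yl]oxiran-2-yl]methyl}oxolan-2-one | O=C1C[C@H](C[C@@H]2O[C@@]2(C)CC/C=C(\C)CCC#CC)[C@@H](CO)O1 | intermediate
19 | (2S,3S)-3-{[(2S,3S)-3-methyl-3-[(3E)-4-methylnon-3-en-7-yn-1-yl]oxiran-2-yl]methyl}-5-oxooxolane-2-carbaldehyde (seco-ynal) | O=C1C[C@H](C[C@@H]2O[C@@]2(C)CC/C=C(\C)CCC#CC)[C@@H](C=O)O1 | intermediate
20 | (1S,3S,4S,7E,11E,13R,14S)-3,4-epoxy-13-[(triethylsilyl)oxy]-17-norcembra-7,11-dien-16,14-olide (14-membered epoxy lactone without the methylene) | O=C1O[C@H]2[C@H](C1)C[C@@H]1O[C@@]1(C)CC/C=C(\C)CC/C=C(\C)[C@H]2O[Si](CC)(CC)CC | intermediate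
21 | (1S,3S,4S,7E,11E,13R,14S)-17-(dimethylamino)-3,4-epoxy-13-[(triethylsilyl)oxy]cembra-7,11-dien-16,14-olide, C15 epimers (Mannich base) | O=C1O[C@H]2[C@H](C1CN(C)C)C[C@@H]1O[C@@]1(C)CC/C=C(\C)CC/C=C(\C)[C@H]2O[Si](CC)(CC)CC | intermediate
22 | N-methyl quaternary salt of 21, 17-(trimethylammonio) iodide (ammonium iodide) | O=C1O[C@H]2[C@H](C1C[N+](C)(C)C)C[C@@H]1O[C@@]1(C)CC/C=C(\C)CC/C=C(\C)[C@H]2O[Si](CC)(CC)CC.[I-] | intermediate
23 | (1S,3S,4S,7E,11E,13R,14S)-3,4-epoxy-13-[(triethylsilyl)oxy]cembra-7,11,15(17)-trien-16,14-olide | C=C1C(=O)O[C@H]2[C@H]1C[C@@H]1O[C@@]1(C)CC/C=C(\C)CC/C=C(\C)[C@H]2O[Si](CC)(CC)CC | intermediate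
24 | (1S,3S,4S,7E,11E,13R,14S)-3,4-epoxy-13-hydroxycembra-7,11,15(17)-trien-16,14-olide | C=C1C(=O)O[C@H]2[C@H]1C[C@@H]1O[C@@]1(C)CC/C=C(\C)CC/C=C(\C)[C@H]2O | intermediate
25 | (1S,3S,4S,7E,11E,13S,14S)-13-acetoxy-3,4-epoxycembra-7,11,15(17)-trien-16,14-olide | C=C1C(=O)O[C@H]2[C@H]1C[C@@H]1O[C@@]1(C)CC/C=C(\C)CC/C=C(\C)[C@@H]2OC(C)=O | target

Total step count: 16.
Longest linear sequence: 15 steps (steps 1–7 and 9–16, from geraniol 1 to 25); step 8 is a one-step side branch.

Steps most likely to fail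

Step 13. What may go wrong: the oxidative cyclisation forms the bond at C11 (exocyclic closure), or intermolecular coupling and hydrosilylation of the aldehyde outrun ring closure. The fallback is a Nozaki–Hiyama–Kishi closure of the same bond. It sets out from 17: hydrozirconation with Cp2Zr(H)Cl (THF, 25 °C, zirconium settling on the methyl-bearing C12 by syn addition) and iodinolysis with I2 would give the E-vinyl iodide silyl ether F1. Bu4NF with AcOH would give the vinyl iodide alcohol F2, and Dess–Martin oxidation the vinyl iodide aldehyde F3. CrCl2 with catalytic NiCl2 in DMSO–THF at high dilution would close the ring to the macrocyclic allylic alcohol F4, the position of iodine fixing C12 as the bonding carbon. Et3SiCl and imidazole then return to the route at 20.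

Step 16. What may go wrong: substitution with allylic transposition (acetate entering at C11), elimination to a diene, or no reaction at the hindered C13. The fallback resets C13 by oxidation and reduction. It sets out from 24: Dess–Martin oxidation would give the C13 enone F5. NaBH4 with CeCl3·7H2O in MeOH at −78 °C should reduce the ketone in the 1,2-sense, with hydride arriving anti to the C14–O bond, to the 13S alcohol F6. Ac2O, pyridine and DMAP then give 25.

Step 7. What may go wrong: direct attack of the selenolate on the secondary carbon of the trisubstituted epoxide before Payne equilibration, giving the regioisomeric hydroxy selenide, or oxidative loss of the selenol. The fallback inverts the tertiary carbon under acid instead. It sets out from 9: Sharpless epoxidation with D-(−)-diethyl tartrate would give the enantiomeric epoxy alcohol F7, and I2, PPh3 and imidazole the epoxy iodide F8. Acetone with catalytic BF3·OEt2 at −30 °C would open the epoxide at tertiary C4 with inversion and close the dioxolane, giving the iodide acetonide F9 with the configuration of 12 at C3 and C4. Giese addition of F9 to 14 with (Me3Si)3SiH would give the acetonide lactone F10, and aqueous acetic acid at 45 °C returns to the route at 15.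

Further compounds
F1 | step 13 | (4S,5S)-5-{[(tert-butyldiphenylsilyl)oxy]methyl}-4-{[(2S,3S)-3-[(3E,7E)-8-iodo-4-methylnona-3,7-dien-1-yl]-3-methyloxiran-2-yl]methyl}oxolan-2-one | O=C1C[C@H](C[C@@H]2O[C@@]2(C)CC/C=C(\C)CC/C=C(\C)I)[C@@H](CO[Si](c3ccccc3)(c3ccccc3)C(C)(C)C)O1
F2 | step 13 | (4S,5S)-5-(hydroxymethyl)-4-{[(2S,3S)-3-[(3E,7E)-8-iodo-4-methylnona-3,7-dien-1-yl]-3-methyloxiran-2-yl]methyl}oxolan-2-one | O=C1C[C@H](C[C@@H]2O[C@@]2(C)CC/C=C(\C)CC/C=C(\C)I)[C@@H](CO)O1
F3 | step 13 | (2S,3S)-3-{[(2S,3S)-3-[(3E,7E)-8-iodo-4-methylnona-3,7-dien-1-yl]-3-methyloxiran-2-yl]methyl}-5-oxooxolane-2-carbaldehyde | O=C1C[C@H](C[C@@H]2O[C@@]2(C)CC/C=C(\C)CC/C=C(\C)I)[C@@H](C=O)O1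
F4 | step 13 | (1S,3S,4S,7E,11E,13R,14S)-3,4-epoxy-13-hydroxy-17-norcembra-7,11-dien-16,14-olide | O=C1O[C@H]2[C@H](C1)C[C@@H]1O[C@@]1(C)CC/C=C(\C)CC/C=C(\C)[C@H]2O
F5 | step 16 | (1S,3S,4S,7E,11E,14S)-3,4-epoxy-13-oxocembra-7,11,15(17)-trien-16,14-olide | C=C1C(=O)O[C@H]2[C@H]1C[C@@H]1O[C@@]1(C)CC/C=C(\C)CC/C=C(\C)C2=O
F6 | step 16 | (1S,3S,4S,7E,11E,13S,14S)-3,4-epoxy-13-hydroxycembra-7,11,15(17)-trien-16,14-olide | C=C1C(=O)O[C@H]2[C@H]1C[C@@H]1O[C@@]1(C)CC/C=C(\C)CC/C=C(\C)[C@@H]2O
F7 | step 7 | [(2R,3R)-3-methyl-3-[(3E)-4-methylnon-3-en-7-yn-1-yl]oxiran-2-yl]methanol | OC[C@H]1O[C@]1(C)CC/C=C(\C)CCC#CC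
F8 | step 7 | (2S,3R)-2-(iodomethyl)-3-methyl-3-[(3E)-4-methylnon-3-en-7-yn-1-yl]oxirane | IC[C@H]1O[C@]1(C)CC/C=C(\C)CCC#CC
F9 | step 7 | (4S,5S)-5-(iodomethyl)-2,2,4-trimethyl-4-[(3E)-4-methylnon-3-en-7-yn-1-yl]-1,3-dioxolane | IC[C@H]1OC(C)(C)O[C@@]1(C)CC/C=C(\C)CCC#CC
F10 | step 7 | (4S,5S)-5-{[(tert-butyldiphenylsilyl)oxy]methyl}-4-{[(4R,5S)-2,2,5-trimethyl-5-[(3E)-4-methylnon-3-en-7-yn-1-yl]-1,3-dioxolan-4-yl]methyl}oxolan-2-one | O=C1C[C@H](C[C@H]2OC(C)(C)O[C@@]2(C)CC/C=C(\C)CCC#CC)[C@@H](CO[Si](c3ccccc3)(c3ccccc3)C(C)(C)C)O1
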